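(The data stem from a simulated flask on assumed constants, and the scatter is random.)

The leftover of starting material at the last noon reading is 0.7%, beside 8.0% of target, so 91.3% of the charge is out of sight. Between the last two noon readings target gained 5.1 percentage points while starting material lost 1.4 points, so target was then being fed from an unseen reservoir through a slow late step, the rate-limiting step for target.

| flask | starting material | partner | protic impurity | temperature | remark | time |
|---|---|---|---|---|---|---|
| summer | 0.30 M | 0.10 M | 0.30 M | 55 °C | run made earlier |  |
| noon | 0.30 M | 0.42 M | 0.30 M | 82 °C | run made earlier |  |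
| alder | 0.30 M | 0.210 M | 0.300 M | 105 °C |  | 30 h |
| cedar | 0.30 M | 0.210 M | 0.300 M | 60 °C |  | 30 h |
| birch | 0.30 M | 0.210 M | 0.300 M | 75 °C |  | 30 h |
| larch | 0.30 M | 0.210 M | 0.300 M | 90 °C |  | 30 h |

- summer (time / h: target / %, starting material / %): 72.0: 0, 64.2; 144: 0, 45.6; 240: 0.5, 30.7; 288: 0.4, 26.1; 360: 1.3, 20.7; 480: 0.3, 14.1
- noon (time / h: target / %, starting material / %): 10.0: 0, 36.2; 15.0: 1.0, 24.7; 25.0: 0, 12.1; 40.0: 2.8, 4.1; 60.0: 2.9, 2.1; 120: 8.0, 0.7

(standard deviation of a reading: 0.5 percentage points)

- the flask that comes out highest in amount of target, in percent of the starting material charged, or "all alike" when all lie within 1.5 percentage points (alder / cedar / birch / larch / all alike)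
- target at the end, in percent of the starting material charged, alder
- target at the end, in percent of the starting material charged, cedar
- target at the end, in percent of the starting material charged, birch
- target at the end, in percent of the starting material charged, larch

- a reading or a percentage of target counts all its forms, free or not
- a reading of starting material is of its free form alone

Those same noon readings give 0.00202 /M/h for G, the late yield rate: target gained per hour per molar of partner charged. It assumes that the reservoir grows with the partner charged.

Ann holds that a flask of 30 h cannot pass what noon reached in 120 h, so she caps alder at the last noon reading, 8.0%. Ben holds that G climbs steeply with temperature. He argues from the summer run, whose highest target reading is 1.3%. Counted as reached by the last summer reading, it puts summer G near 2.71 × 10⁻⁴ /M/h, and the true figure may be lower, since that last reading is 0.3%. Noon's G is 7.47 times that figure. Ben carries the same factor per degree from noon's 82 °C up to alder's 105 °C, which gives about 0.0112 /M/h. Multiplied by alder's 0.210 M of partner and its 30 h, that is 7.07%.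

Ann answers that this figure is rough, and it is. I still side with Ben: I expect alder, hotter than the others, to come first, near 7.07%.

The forecast stays under Ann's cap and under my figure, with alder first at 6%, larch 1.8%, birch 0.4% and cedar 0.05%, and it says “The hottest flask should win”.

The simulation gives alder first at 12.8%, then larch 2.48%, birch 0.249% and cedar 0.0133%.

    starting material + partner → intermediate + released group (k = 6.50 × 10⁻⁵ /M/s, Ea = 89.0 kJ/mol)
    starting material + target ⇌ idle adduct, settled at all times (K = 1.30 /M, ΔH = −90.0 kJ/mol)
    2 starting material → self-condensation product (k = 3.00 × 10⁻⁵ /M/s, Ea = 93.0 kJ/mol)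
    intermediate → target (k = 1.10 × 10⁻⁶ /s, Ea = 123 kJ/mol)
    starting material + protic impurity → quenched substrate (k = 7.20 × 10⁻⁵ /M/s, Ea = 86.0 kJ/mol)
    (constants at 90 °C)

Alder's own G, averaged over its run, is 0.0202 /M/h, which is 1.80 times Ben's figure, and alder passes noon's last reading. Ann's cap holds at larch, birch and cedar, which all stay under it. Now take a neighbouring flask, alder with 0.36 M of partner. Alder's G gives it 21.9%. The flask gives 18.4%, so the reckoning overshoots by 3.5 points, and at the end of that flask 24.9% of the starting material charged stands as intermediate.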